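## Structural features

The target is 7-hydroxy-3,5,6,8-tetramethoxy-2-(4-methoxyphenyl)-4H-chromen-4-one. A benzene ring A is fused through C4a–C8a to the γ-pyranone ring C, and a 4-methoxyphenyl ring B is attached to C2 by a single bond. There is no stereocentre and no stereogenic double bond, so the whole problem is one of constitution. Ring A is hexasubstituted: five contiguous oxygens run from C5 to C8a (methoxy at C5, C6 and C8, a free hydroxyl at C7, the ring oxygen at C8a), and C4a carries the C4 carbonyl. The real difficulty is twofold: one free hydroxyl (C7) must be placed among four methyl ethers on a crowded ring, and the two oxygens ortho to C4a must be told apart, because one becomes O1 and the other the C5 methoxy group. The sensitive points are the electron-rich ring A, which oxidises easily to quinones once phenols are unmasked, the C5 methoxy group peri to the carbonyl, which Lewis acids cleave by chelation, and the base-labile 1,3-dicarbonyl stage before ring C is closed. Two features are exploited. C4 is a carbonyl carbon between C4a of ring A and the methoxy-bearing C3, so it can arrive as carbon monoxide between an aryl iodide and a ketone enolate. Ring A without ring C has a mirror plane through C4a and C7, so the C5 and C8a oxygens can be carried as a pair of identical groups until ring closure differentiates them.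

## Logic of the disconnections

15 from 14: the benzyl–oxygen bond at C7 is the last protecting-group bond to be cut. The C7 hydroxyl must be the only oxygen without methyl at the end, and hydrogenolysis touches neither the methyl ethers nor the pyranone. Nothing is gained in skeleton; what is gained is the differentiation of O7. The forward step must spare the C2=C3 bond.

14 from 13: the O–CH3 bond at C5 is cut. Without this methyl, the two oxygens flanking C4a are equivalent in everything that precedes. An iodide already carrying the C5 methyl could come from 7 only by mono-methylation of two equivalent hydroxyls, which is statistical. The demand is a methylation of a chelated hydroxyl, made unambiguous by the benzyl group still on O7.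

13 from 11 (through 12): the O1–C2 bond of ring C is cut, which is the classical flavone retron of a 2-hydroxyaryl 1,3-diketone. Because 12 has two equivalent ortho hydroxyls, either closure gives the same chromenone. Ring C is opened to an acyclic dicarbonyl. The forward step needs one acid that removes two acetals and dehydrates, yet leaves the benzyl ether.

11 from 9, 10 and carbon monoxide: the C4a–C4 and C4–C3 bonds are cut. This splits the molecule into a ring A iodide and a ring B ketone of similar size, with C4 as a one-carbon gas. The demand is that CO inserts before the enolate couples, at an iodide with two ortho substituents.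

9 from 7: the two O–CH2OCH3 bonds are cut. The acetal is stable to base and palladium, small enough beside iodine, and is removed by the acid that closes ring C. The forward step is a double alkylation of hindered phenols.

7 from 6: the C–I bond is cut. The iodinated carbon is the only unsubstituted ring position and lies between two hydroxyls, so regiochemistry is not in question. Iodination must outrun oxidation of the diol.

6 from 4: both aryl C–O bonds are cut back to C–Br. One double operation keeps the symmetry. It requires C–O coupling with hydroxide at two electron-rich, ortho-substituted bromides.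

4 from 2: both C–Br bonds are cut. The methoxy groups direct ortho/para, and the central benzyloxy group, twisted out of plane, does not compete. The demand is clean double substitution without attack para to the benzyloxy group.

2 from 1: the O–benzyl bond is cut, which leads to a cheap phenol whose hydroxyl already sits between two methoxy groups, as O7 does in the target.

## Other disconnections considered

Alternative 1: Here C8a–O1, C4a–C4 and O1–C2 are all cut at once, and ring A arrives as a symmetric aryne. Flavone A1 would form from the silyl triflate A2 and the β-methoxyacrylic acid A3 (either alkene isomer should serve). Fluoride releases the aryne, the carboxylate of A3 adds, the aryl anion attacks the ester carbonyl so that the acyl group ends on the neighbouring carbon, and the resulting phenoxide displaces the β-methoxy group by addition–elimination.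
- In its favour: three bonds and ring C in one flask, against two bonds and no ring in step 6, so this is the better key step in bond economy. It needs neither CO nor palladium, which is an operational advantage. The aryne is mirror-symmetric, so its regiochemistry is as unambiguous as that of 9, an equal point.
- Against it: the oxygen pattern is wrong at C6/C7. A1 carries both as one acetonide, and its cleavage gives the catechol A4. The target needs methyl on O6 and hydrogen on O7, whereas the more acidic O7, para to the carbonyl, is expected to alkylate first. Protection of O7, methylation of O6 and deprotection would follow, so at least four steps after the key step against three in the chosen plan. The acid needed to open a catechol acetonide also endangers the C5 methoxy group.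
- A2 is a hexasubstituted arene (silyl, triflate, four oxygens) and should take more than the five steps that lead to 9.
- Mechanistically, the acyl shift passes through a strained four-membered transition structure, and protonation of the aryl anion (plain O-arylation) competes. In step 6 the corresponding side path, direct α-arylation, is held back by the ortho groups.
- On balance it has the stronger key step, but the differentiation problem is moved to a place where the substrate offers no help, and the route is longer.

Alternative 2: The cut is C8–C8a in the key step, with C5–C4a made one step earlier, so ring A is built last on a finished pyranone. Heating cyclobutenone A6 in toluene should open the four-membered ring, with the hydroxyl rotating outward, to a vinylketene. This closes by 6π electrocyclization onto the pyranone C=C and tautomerises to hydroquinone A5. A6 would come from the mixed squarate A7 and the metalated form of bromopyranone A8.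
- In its favour: every oxygen of ring A gets its place and its substituent from the squarate, without aromatic substitution chemistry. The key step is thermal and reagent-free, operationally better than step 6. O7 is marked from the start by tert-butyl, equal to the benzyl group of the chosen plan. Only two steps follow (double O-methylation, acidolysis), one fewer than after step 6, which is a better point.
- Against it: halogen–metal exchange on A8 must work beside an electrophilic pyranone carbonyl and an acidic ring C–H.
- The addition to A7 must choose the carbonyl next to the methoxy-bearing carbon, and only the size difference between tert-butoxy and methoxy guides it. The wrong choice gives the 6-tert-butoxy-7-methoxy isomer.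
- The tert-butyl enol ether may lose isobutene at the temperature of the rearrangement. The closure is onto a pyranone double bond with some aromatic character, and A5 is an air-sensitive hydroquinone.
- A7 and A8 each need a synthesis of their own, so the step count should exceed nine.
- On balance it addresses ring A directly and avoids metals in the key step, but it rests on two weakly controlled selectivities where the chosen plan rests on symmetry.

Alternative 3: Only C4–C4a is cut; the aryl–O1 and O1–C2 bonds exist beforehand in the 3-aryloxyacrylic acid A10, made from phenol A11. Oxalyl chloride and then SnCl4 (tetravalent tin) would generate an acylium carbon that attacks the single unsubstituted carbon of ring A and gives A9.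
- In its favour: A9 is the same compound as 14, so only the hydrogenolysis follows. That is one step after the key step against three, with no late methylation, a clear advantage. The Friedel–Crafts closure has only one position to go to, which is equal to the chosen plan in regiochemical certainty. It needs no CO.
- Against it: A11 is unsymmetrical. Its two oxygens that become O1 and the C5 methoxy must be differentiated on the benzene ring, by mono-functionalisation of a symmetric precursor or by introducing them one after the other. This is exactly the desymmetrisation the chosen plan avoids.
- A10 must have the carboxyl cis to the aryloxy group, and its enol ether must survive acid chloride formation.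
- SnCl4 can chelate the C4 carbonyl and the C5 methoxy oxygen of the product and cleave that methyl, or attack the benzyl ether.
- On balance the end game is shorter and the closure well suited to the electron-rich ring, but the front end is longer and less certain, so the total is expected to be similar or longer.

Key step: step 6

Remark: the 1,3-diketones 11 and 12 are written as their chelated enol tautomers, which equilibrate freely with the diketo forms. Phenoxide and enolate salts of numbered compounds carry no numbers of their own.

## Route

Step 1
Reactants: 1 2,6-dimethoxyphenol
Product: 2 2-(benzyloxy)-1,3-dimethoxybenzene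
Conditions: BnBr (1.1 equiv), K2CO3 (1.5 equiv), DMF, 60 °C
Reagents that add atoms: benzyl bromide, BrCc1ccccc1
Why: Williamson ether synthesis; the phenoxide of this hindered but acidic phenol should be alkylated cleanly by the reactive benzylic bromide, and the benzyl ether then masks the future C7 oxygen until the last step.

Step 2
Reactants: 2 2-(benzyloxy)-1,3-dimethoxybenzene
Product: 4 3-(benzyloxy)-1,5-dibromo-2,4-dimethoxybenzene, via monobromide 3 (not isolated)
Conditions: NBS (2.05 equiv), MeCN, 0 °C → rt, dark
Reagents that add atoms: N-bromosuccinimide, BrN1C(=O)CCC1=O
Why: Electrophilic aromatic bromination; each methoxy group directs to its free ortho position, which is also para to the other methoxy group, while the central benzyloxy group is twisted out of plane by its two neighbours and activates its para position only weakly. The 1,5-dibromide is therefore expected, as is usual for 1,2,3-trialkoxybenzenes, and ionic conditions in the dark avoid benzylic bromination.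

Step 3
Reactants: 4 3-(benzyloxy)-1,5-dibromo-2,4-dimethoxybenzene
Product: 6 5-(benzyloxy)-4,6-dimethoxybenzene-1,3-diol, via bromophenol 5 (not isolated)
Conditions: Pd2(dba)3 (2 mol%), tBuXPhos (8 mol%), KOH (6 equiv), 1,4-dioxane/H2O (1:1), degassed, 100 °C; then aq. HCl to pH 3 under N2
Reagents that add atoms: potassium hydroxide, [K+].[OH-]
Why: Palladium-catalysed C–O cross-coupling of aryl bromides with hydroxide (Buchwald–Hartwig type); the bulky biarylphosphine should make C–O reductive elimination faster than diaryl ether formation, and each bromide has only one ortho substituent. Benzyl and methyl ethers are inert to hot aqueous base, and exclusion of air protects the electron-rich bis-phenoxide.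

Step 4
Reactants: 6 5-(benzyloxy)-4,6-dimethoxybenzene-1,3-diol
Product: 7 5-(benzyloxy)-2-iodo-4,6-dimethoxybenzene-1,3-diol
Conditions: NIS (1.05 equiv), MeCN, −10 → 0 °C, dark
Reagents that add atoms: N-iodosuccinimide, IN1C(=O)CCC1=O
Why: Electrophilic aromatic iodination; the carbon between the two hydroxyls is the only unsubstituted ring position and is activated by both of them, so substitution can occur nowhere else. The acid-free reagent at low temperature should keep oxidation of the diol to a quinone behind C-iodination.

Step 5
Reactants: 7 5-(benzyloxy)-2-iodo-4,6-dimethoxybenzene-1,3-diol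
Product: 9 1-(benzyloxy)-4-iodo-2,6-dimethoxy-3,5-bis(methoxymethoxy)benzene, via monoacetal 8 (not isolated)
Conditions: NaH (2.5 equiv), MOMCl (2.5 equiv), THF/DMF (4:1), 0 °C → rt
Reagents that add atoms: chloromethyl methyl ether, COCCl
Why: Williamson-type O-alkylation of the bis-phenoxide with a small, highly reactive α-chloro ether, which should tolerate the iodine and methoxy neighbours. The two identical acetals keep the mirror symmetry of ring A and mask the phenols from the basic key step.

Step 6
Reactants: 9 1-(benzyloxy)-4-iodo-2,6-dimethoxy-3,5-bis(methoxymethoxy)benzene; 10 2-methoxy-1-(4-methoxyphenyl)ethanone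
Product: 11 (2E)-1-[4-(benzyloxy)-3,5-dimethoxy-2,6-bis(methoxymethoxy)phenyl]-3-hydroxy-2-methoxy-3-(4-methoxyphenyl)prop-2-en-1-one
Conditions: 10 (2.2 equiv), NaN(SiMe3)2 (2.1 equiv), THF, 0 °C; then 9, Pd(OAc)2 (5 mol%), Xantphos (7.5 mol%), CO (2 bar), 1,4-dioxane, 80 °C; then aq. NH4Cl
Reagents that add atoms: carbon monoxide, [C-]#[O+]
Why: Pd(OAc)2 is reduced in the flask by phosphine and enolate to zerovalent palladium, which inserts into the C–I bond of 9; CO then inserts into the aryl–palladium bond to give an aroyl–palladium iodide, and this makes the C4a–C4 bond. The sodium enolate of 10 replaces iodide on palladium, and C–C reductive elimination (equivalently, attack of the enolate carbon on the acyl group) makes the C4–C3 bond and returns zerovalent palladium. The closest known reaction type is the palladium-catalysed carbonylative α-arylation of aryl ketones with aryl iodides, which gives 1,3-diketones directly. No ring is closed and no stereocentre is created, since C3 ends as an enol carbon, is configurationally labile in the diketo tautomer and is planar in the target. The selectivity needed is CO insertion before enolate capture, that is carbonylative and not direct α-arylation; the two ortho acetal oxygens of 9 slow transmetalation and reductive elimination at the crowded aryl–palladium stage far more than they slow insertion of the small CO ligand, and CO pressure together with the wide bite angle of Xantphos, which speeds reductive elimination from the acyl complex, works in the same direction. C-acylation should prevail over O-acylation because the bond is formed on palladium from a carbon-bound enolate. The 1,3-diketone is more acidic than 10 and is deprotonated at once by the second equivalent of enolate to a chelated sodium diketonate, which shields it from a second acylation and from retro-Claisen cleavage until the NH4Cl quench. Benzyl, methyl and methoxymethyl ethers are inert to this basic, non-nucleophilic medium.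

Step 7
Reactants: 11 (2E)-1-[4-(benzyloxy)-3,5-dimethoxy-2,6-bis(methoxymethoxy)phenyl]-3-hydroxy-2-methoxy-3-(4-methoxyphenyl)prop-2-en-1-one
Product: 13 7-(benzyloxy)-5-hydroxy-3,6,8-trimethoxy-2-(4-methoxyphenyl)-4H-chromen-4-one, via bis-phenol 12 (not isolated)
Conditions: HCl (3 M in MeOH), THF, 60 °C
Reagents that add atoms: none
Why: Acid-catalysed transacetalisation to methanol removes both methoxymethyl groups; one of the two phenols then adds to the carbonyl that bears ring B and water is lost, the cyclodehydration of a 2-hydroxyaryl 1,3-diketone known from Baker–Venkataraman flavone syntheses. The two ortho hydroxyls are symmetry-equivalent, so either closure gives the same chromenone, and the benzyl and methyl ethers should withstand methanolic HCl.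

Step 8
Reactants: 13 7-(benzyloxy)-5-hydroxy-3,6,8-trimethoxy-2-(4-methoxyphenyl)-4H-chromen-4-one
Product: 14 7-(benzyloxy)-3,5,6,8-tetramethoxy-2-(4-methoxyphenyl)-4H-chromen-4-one
Conditions: MeI (5 equiv), K2CO3 (3 equiv), DMF, 50 °C
Reagents that add atoms: iodomethane, CI
Why: Williamson O-methylation; the C5 hydroxyl is the only free hydroxyl, so no selectivity is required. Although it is hydrogen-bonded to the C4 carbonyl, its phenoxide should be methylated under these forcing conditions, which are standard for 5-hydroxyflavones.

Step 9
Reactants: 14 7-(benzyloxy)-3,5,6,8-tetramethoxy-2-(4-methoxyphenyl)-4H-chromen-4-one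
Product: 15 7-hydroxy-3,5,6,8-tetramethoxy-2-(4-methoxyphenyl)-4H-chromen-4-one
Conditions: H2 (1 atm), Pd on carbon (10 wt%), EtOAc/MeOH (1:1), rt
Reagents that add atoms: none
Why: Hydrogenolysis of the benzyl aryl ether; the tetrasubstituted C2=C3 bond of the chromenone and the aryl methyl ethers should be inert at one atmosphere and room temperature, so only the C7 hydroxyl is set free.

## Compound list

1 | 2,6-dimethoxyphenol | COc1cccc(OC)c1O | starting material
2 | 2-(benzyloxy)-1,3-dimethoxybenzene | COc1cccc(OC)c1OCc1ccccc1 | intermediate
3 | 2-(benzyloxy)-4-bromo-1,3-dimethoxybenzene | COc1ccc(Br)c(OC)c1OCc1ccccc1 | intermediate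
4 | 3-(benzyloxy)-1,5-dibromo-2,4-dimethoxybenzene | COc1c(Br)cc(Br)c(OC)c1OCc1ccccc1 | intermediate
5 | 3-(benzyloxy)-5-bromo-2,4-dimethoxyphenol | COc1c(O)cc(Br)c(OC)c1OCc1ccccc1 | intermediate
6 | 5-(benzyloxy)-4,6-dimethoxybenzene-1,3-diol | COc1c(O)cc(O)c(OC)c1OCc1ccccc1 | intermediate
7 | 5-(benzyloxy)-2-iodo-4,6-dimethoxybenzene-1,3-diol | COc1c(O)c(I)c(O)c(OC)c1OCc1ccccc1 | intermediate
8 | 3-(benzyloxy)-6-iodo-2,4-dimethoxy-5-(methoxymethoxy)phenol | COCOc1c(I)c(O)c(OC)c(OCc2ccccc2)c1OC | intermediate
9 | 1-(benzyloxy)-4-iodo-2,6-dimethoxy-3,5-bis(methoxymethoxy)benzene | COCOc1c(I)c(OCOC)c(OC)c(OCc2ccccc2)c1OC | intermediate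
10 | 2-methoxy-1-(4-methoxyphenyl)ethanone | COCC(=O)c1ccc(OC)cc1 | starting material
11 | (2E)-1-[4-(benzyloxy)-3,5-dimethoxy-2,6-bis(methoxymethoxy)phenyl]-3-hydroxy-2-methoxy-3-(4-methoxyphenyl)prop-2-en-1-one | COc1ccc(cc1)/C(O)=C(OC)/C(=O)c1c(OCOC)c(OC)c(OCc2ccccc2)c(OC)c1OCOC | intermediate
12 | (2E)-1-[4-(benzyloxy)-2,6-dihydroxy-3,5-dimethoxyphenyl]-3-hydroxy-2-methoxy-3-(4-methoxyphenyl)prop-2-en-1-one | COc1ccc(cc1)/C(O)=C(OC)/C(=O)c1c(O)c(OC)c(OCc2ccccc2)c(OC)c1O | intermediate
13 | 7-(benzyloxy)-5-hydroxy-3,6,8-trimethoxy-2-(4-methoxyphenyl)-4H-chromen-4-one | COc1ccc(-c2oc3c(OC)c(OCc4ccccc4)c(OC)c(O)c3c(=O)c2OC)cc1 | intermediate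
14 | 7-(benzyloxy)-3,5,6,8-tetramethoxy-2-(4-methoxyphenyl)-4H-chromen-4-one | COc1ccc(-c2oc3c(OC)c(OCc4ccccc4)c(OC)c(OC)c3c(=O)c2OC)cc1 | intermediate
15 | 7-hydroxy-3,5,6,8-tetramethoxy-2-(4-methoxyphenyl)-4H-chromen-4-one | COc1ccc(-c2oc3c(OC)c(O)c(OC)c(OC)c3c(=O)c2OC)cc1 | target

## Step count and least certain steps

Total step count: 9. Longest linear sequence: 9 steps (1 to 15); ketone 10 enters at step 6.

Step 6 (key step). The most likely failures are processes at palladium: slow oxidative addition and CO insertion at the electron-rich, doubly ortho-substituted iodide, leading to hydrodeiodination; coupling of the enolate before CO has inserted; or O-acylation of the enolate. The fallback leaves palladium and CO and sets out from 9. Iodine–magnesium exchange (iPrMgCl·LiCl, THF, −20 °C) and carboxylation with CO2, with a buffered work-up that spares the acetals, should give 4-(benzyloxy)-3,5-dimethoxy-2,6-bis(methoxymethoxy)benzoic acid F1. 1,1'-Carbonyldiimidazole in THF converts it into [4-(benzyloxy)-3,5-dimethoxy-2,6-bis(methoxymethoxy)phenyl](1H-imidazol-1-yl)methanone F2. C-acylation of the lithium enolate of 10 (LiN(SiMe3)2, 2.2 equiv, THF, −78 → 0 °C) by F2, a Claisen-type acylation, comes back to the route at 11.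

Step 3. What may go wrong is incomplete exchange of the second bromide, hydrodebromination or diaryl ether formation at the electron-rich ring, and air oxidation of the bis-phenoxide in hot base. The fallback makes the C–O bonds through boron and sets out from 4. Double Miyaura borylation (B2pin2, Pd(dppf)Cl2, KOAc, 1,4-dioxane, 90 °C) should give 2,2'-[5-(benzyloxy)-4,6-dimethoxy-1,3-phenylene]bis(4,4,5,5-tetramethyl-1,3,2-dioxaborolane) F3. Oxidation of both C–B bonds under nearly neutral conditions (NaBO3·4H2O, THF/H2O, rt) returns to the route at 6.

Step 4. The risk is oxidation of the para-alkoxy-substituted diol to a quinone in competition with C-iodination. The fallback changes the order and the mechanism and sets out from 6. Protection first (NaH, MOMCl, THF/DMF, 0 °C) gives 3-(benzyloxy)-2,4-dimethoxy-1,5-bis(methoxymethoxy)benzene F4, which is no longer a phenol. Deprotonative lithiation at the carbon between the two acetal oxygens (n-BuLi, THF, −40 → 0 °C, kept cold to avoid metalation of the benzylic CH2) and quenching with I2 returns to the route at 9, so that 7 and step 5 are bypassed.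

Step 7. The acid strength needed to complete the dehydration may overlap with the onset of benzyl ether cleavage, so partial loss of the protecting group is the main concern. The fallback removes the benzyl group on purpose and puts it back selectively; it sets out from 11. Hydrogenolysis (H2, Pd on carbon, EtOAc) gives (2E)-3-hydroxy-1-[4-hydroxy-3,5-dimethoxy-2,6-bis(methoxymethoxy)phenyl]-2-methoxy-3-(4-methoxyphenyl)prop-2-en-1-one F5. Stronger acid can then be used freely (conc. HCl in MeOH, reflux) and should give 5,7-dihydroxy-3,6,8-trimethoxy-2-(4-methoxyphenyl)-4H-chromen-4-one F6. Because the C5 hydroxyl is tied up in a hydrogen bond to the carbonyl and the C7 hydroxyl is the more acidic, one equivalent of benzyl bromide with K2CO3 in acetone at rt should benzylate O7 only and return to the route at 13.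

## Further compounds

F1 | step 6 | 4-(benzyloxy)-3,5-dimethoxy-2,6-bis(methoxymethoxy)benzoic acid | COCOc1c(C(=O)O)c(OCOC)c(OC)c(OCc2ccccc2)c1OC
F2 | step 6 | [4-(benzyloxy)-3,5-dimethoxy-2,6-bis(methoxymethoxy)phenyl](1H-imidazol-1-yl)methanone | COCOc1c(C(=O)n2ccnc2)c(OCOC)c(OC)c(OCc2ccccc2)c1OC
F3 | step 3 | 2,2'-[5-(benzyloxy)-4,6-dimethoxy-1,3-phenylene]bis(4,4,5,5-tetramethyl-1,3,2-dioxaborolane) | COc1c(B2OC(C)(C)C(C)(C)O2)cc(B2OC(C)(C)C(C)(C)O2)c(OC)c1OCc1ccccc1
F4 | step 4 | 3-(benzyloxy)-2,4-dimethoxy-1,5-bis(methoxymethoxy)benzene | COCOc1cc(OCOC)c(OC)c(OCc2ccccc2)c1OC
F5 | step 7 | (2E)-3-hydroxy-1-[4-hydroxy-3,5-dimethoxy-2,6-bis(methoxymethoxy)phenyl]-2-methoxy-3-(4-methoxyphenyl)prop-2-en-1-one | COc1ccc(cc1)/C(O)=C(OC)/C(=O)c1c(OCOC)c(OC)c(O)c(OC)c1OCOC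
F6 | step 7 | 5,7-dihydroxy-3,6,8-trimethoxy-2-(4-methoxyphenyl)-4H-chromen-4-one | COc1ccc(-c2oc3c(OC)c(O)c(OC)c(O)c3c(=O)c2OC)cc1
A1 | alternative 1 | 3,5,8-trimethoxy-6,7-(isopropylidenedioxy)-2-(4-methoxyphenyl)-4H-chromen-4-one | COc1ccc(-c2oc3c(OC)c4OC(C)(C)Oc4c(OC)c3c(=O)c2OC)cc1
A2 | alternative 1 | 4,7-dimethoxy-2,2-dimethyl-6-(trimethylsilyl)-1,3-benzodioxol-5-yl trifluoromethanesulfonate | COc1c(OS(=O)(=O)C(F)(F)F)c([Si](C)(C)C)c(OC)c2OC(C)(C)Oc12
A3 | alternative 1 | (2Z)-2,3-dimethoxy-3-(4-methoxyphenyl)prop-2-enoic acid | CO/C(=C(\OC)C(=O)O)c1ccc(OC)cc1
A4 | alternative 1 | 6,7-dihydroxy-3,5,8-trimethoxy-2-(4-methoxyphenyl)-4H-chromen-4-one | COc1ccc(-c2oc3c(OC)c(O)c(O)c(OC)c3c(=O)c2OC)cc1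
A5 | alternative 2 | 7-tert-butoxy-5,8-dihydroxy-3,6-dimethoxy-2-(4-methoxyphenyl)-4H-chromen-4-one | COc1ccc(-c2oc3c(O)c(OC(C)(C)C)c(OC)c(O)c3c(=O)c2OC)cc1
A6 | alternative 2 | 2-tert-butoxy-4-hydroxy-3-methoxy-4-[5-methoxy-6-(4-methoxyphenyl)-4-oxo-4H-pyran-3-yl]cyclobut-2-en-1-one (racemic) | COc1ccc(cc1)-c1occ(c(=O)c1OC)C1(O)C(OC)=C(OC(C)(C)C)C1=O
A7 | alternative 2 | 3-tert-butoxy-4-methoxycyclobut-3-ene-1,2-dione | COC1=C(OC(C)(C)C)C(=O)C1=O
A8 | alternative 2 | 5-bromo-3-methoxy-2-(4-methoxyphenyl)-4H-pyran-4-one | COc1ccc(cc1)-c1occ(Br)c(=O)c1OC
A9 | alternative 3 | 7-(benzyloxy)-3,5,6,8-tetramethoxy-2-(4-methoxyphenyl)-4H-chromen-4-one | COc1ccc(-c2oc3c(OC)c(OCc4ccccc4)c(OC)c(OC)c3c(=O)c2OC)cc1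
A10 | alternative 3 | (2E)-3-[3-(benzyloxy)-2,4,5-trimethoxyphenoxy]-2-methoxy-3-(4-methoxyphenyl)prop-2-enoic acid | COc1ccc(cc1)/C(Oc1cc(OC)c(OC)c(OCc2ccccc2)c1OC)=C(\OC)C(=O)O
A11 | alternative 3 | 3-(benzyloxy)-2,4,5-trimethoxyphenol | COc1cc(O)c(OC)c(OCc2ccccc2)c1OC
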